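The 14-membered ring is closed at C2–C3, the bond between the lactone carbinol C2 and the allylic carbinol C3, which with the C4=C5 alkene forms a 1-ene-3,4-diol retron. An intramolecular γ-alkoxyallylchromium addition makes this bond: the bis(4-methoxybenzyl) acetal of a geranyl-derived enal becomes an allylchromium that attacks a C2 aldehyde through C3. One operation closes the carbocycle, sets C2 and C3 (anti), rebuilds the E C4=C5 alkene and, by acyl shift from O13 to O2, delivers the trans γ-lactone. The precursor is an open-chain acetal aldehyde whose C1 stereocentre is held in a temporary δ-lactone on O13.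

Key step: step 11

Remark (numbering): cembrane numbering is used throughout: C1 = ring-fusion CH bearing C15; C2 = lactone O–CH; C3 = CH(OH); C4(C18)=C5; C8(C19)=C9; C12 = C(OH)(C20H2OH); C13 = CH(OH); C14 = CH2; C15, C16, C17 = α-carbon, carbonyl and methylene of the lactone. PMB = 4-methoxybenzyl.

Step 1
Reactants: 1 geranyl bromide; 2 2-methylprop-2-en-1-ol
Product: 4 (5E)-6,10-dimethyl-2-methylideneundeca-5,9-dien-1-ol, via dilithium dianion 3 (not isolated)
Conditions: 2, n-BuLi (2.2 equiv), TMEDA, Et2O, 0 → 23 °C; then 1, −78 → 0 °C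
Reagents that add atoms: none
Why: Double deprotonation of 2 gives the C,O-dianion 3, whose allylic carbanion should displace the primary allylic bromide of 1 in an SN2 dianion alkylation, joining C10 to C11 and leaving both trisubstituted alkenes, including the E-configured C8=C9, untouched.

Step 2
Reactants: 4
Product: 5 (R)-{2-[(3E)-4,8-dimethylnona-3,7-dien-1-yl]oxiran-2-yl}methanol
Conditions: Ti(OiPr)4 (10 mol%), D-(−)-diisopropyl tartrate (12 mol%), t-BuOOH, 4 Å MS, CH2Cl2, −20 °C
Reagents that add atoms: tert-butyl hydroperoxide, CC(C)(C)OO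
Why: Sharpless asymmetric epoxidation of a 2-substituted allylic alcohol is directed by the hydroxyl, so the isolated trisubstituted alkenes should not react, and D-(−)-tartrate should deliver oxygen to the face that gives the (R)-oxirane, which fixes the configuration of C12.

Step 3
Reactants: 5
Product: 6 (S)-2-[(3E)-4,8-dimethylnona-3,7-dien-1-yl]oxirane-2-carbaldehyde
Conditions: Dess–Martin periodinane, NaHCO3, CH2Cl2, 0 → 23 °C
Reagents that add atoms: none
Why: Buffered Dess–Martin oxidation should give the aldehyde without opening the oxirane, and the quaternary α-carbon excludes epimerisation.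

Step 4
Reactants: 6
Product: 8 (1S)-1-{(2S)-2-[(3E)-4,8-dimethylnona-3,7-dien-1-yl]oxiran-2-yl}but-3-en-1-ol, via diisopinocampheylborinate 7 (not isolated)
Conditions: salt-free (−)-Ipc2B(allyl), Et2O, −78 °C; then NaOH, H2O2, 0 °C
Reagents that add atoms: (−)-B-allyldiisopinocampheylborane, C=CCB([C@@H]1C[C@@H]2C[C@@H](C2(C)C)[C@H]1C)[C@@H]1C[C@@H]2C[C@@H](C2(C)C)[C@H]1C
Why: Brown allylboration through a closed chair transition state should add allyl to the Si face under reagent control, overriding the small bias of the neighbouring quaternary oxirane and setting C13 as S.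

Step 5
Reactants: 8
Product: 9 (4S,5S,8E)-5-[(4-methoxybenzyloxy)methyl]-9,13-dimethyltetradeca-1,8,12-triene-4,5-diol
Conditions: 4-methoxybenzyl alcohol (5 equiv), NaH, DMF, 60 °C
Reagents that add atoms: 4-methoxybenzyl alcohol, COc1ccc(CO)cc1
Why: Base-mediated SN2 opening of the oxirane by 4-methoxybenzyl alkoxide should occur at the unsubstituted carbon C20, so C12 and C13 keep their configuration, and a reversible Payne rearrangement of the alkoxide does not change the outcome because only the terminal oxirane offers an unhindered primary carbon.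

Step 6
Reactants: 9
Product: 10 (4S,5S,8E)-5-hydroxy-5-[(4-methoxybenzyloxy)methyl]-9,13-dimethyltetradeca-1,8,12-trien-4-yl prop-2-enoate
Conditions: acryloyl chloride, Et3N, DMAP (cat.), CH2Cl2, −20 → 0 °C
Reagents that add atoms: acryloyl chloride, C=CC(=O)Cl
Why: Acylation with acryloyl chloride should take place only at the secondary C13 hydroxyl, the tertiary C12 hydroxyl being too hindered (chemoselective esterification).

Step 7
Reactants: 10
Product: 12 (6S)-6-[(2S,5E,9E)-2-hydroxy-1-(4-methoxybenzyloxy)-6,10-dimethyl-11-oxoundeca-5,9-dien-2-yl]-5,6-dihydro-2H-pyran-2-one, via dihydropyranone 11 (not isolated)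
Conditions: second-generation Grubbs catalyst (5 mol%), CH2Cl2 (2 mM), 40 °C; then concentration, methacrolein (10 equiv), second-generation Hoveyda–Grubbs catalyst (5 mol%), 40 °C
Reagents that add atoms: methacrolein, CC(=C)C=O
Why: Ring-closing metathesis of the acrylate and the allyl group should close the six-membered unsaturated lactone 11 fast, and cross-metathesis of the terminal isopropylidene group with methacrolein should then give the thermodynamically favoured (E)-2-methyl enal (C3, C4, C18), the internal C8=C9 alkene being more hindered and the lactone alkene electron-poor.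

Step 8
Reactants: 12
Product: 14 (6S)-6-[(2S,5E,9E)-1,11,11-tris(4-methoxybenzyloxy)-6,10-dimethyl-2-(trimethylsilyloxy)undeca-5,9-dien-2-yl]-5,6-dihydro-2H-pyran-2-one, via hydroxy acetal 13 (not isolated)
Conditions: 4-MeOC6H4CH2OSiMe3 (2.5 equiv), Me3SiOTf (5 mol%), CH2Cl2, −78 °C; then 2,6-lutidine, Me3SiOTf (1.3 equiv), −78 → −40 °C
Reagents that add atoms: (4-methoxybenzyloxy)trimethylsilane, COc1ccc(CO[Si](C)(C)C)cc1; trimethylsilyl triflate, C[Si](C)(C)OS(=O)(=O)C(F)(F)F
Why: Noyori acetalisation (silyl ether plus catalytic silyl triflate at −78 °C) should convert the enal into its bis(4-methoxybenzyl) acetal without conjugate addition or alkene migration, and silyl triflate with 2,6-lutidine should then cap the tertiary C12 hydroxyl as its trimethylsilyl ether.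

Step 9
Reactants: 14
Product: 15 (4R,6S)-4-(1,3-dithian-2-yl)-6-[(2S,5E,9E)-1,11,11-tris(4-methoxybenzyloxy)-6,10-dimethyl-2-(trimethylsilyloxy)undeca-5,9-dien-2-yl]tetrahydro-2H-pyran-2-one
Conditions: 1,3-dithiane, n-BuLi, THF, −30 °C; HMPA; 14, −78 °C; aq. NH4Cl
Reagents that add atoms: 1,3-dithiane, C1CSCSC1
Why: Michael addition of the dithiane anion (a formyl anion equivalent, Corey–Seebach umpolung) in the presence of HMPA should occur at C1 by axial attack anti to the C13 substituent of the half-chair lactone, giving the 4,6-trans lactone and thereby setting C1 as R.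

Step 10
Reactants: 15
Product: 16 (2S,4R)-6-oxo-2-[(2S,5E,9E)-1,11,11-tris(4-methoxybenzyloxy)-6,10-dimethyl-2-(trimethylsilyloxy)undeca-5,9-dien-2-yl]tetrahydro-2H-pyran-4-carbaldehyde
Conditions: MeI, CaCO3, MeCN/H2O (9:1), 40 °C
Reagents that add atoms: water, O
Why: Alkylative hydrolysis of the dithiane (S-methylation, then attack of water) under CaCO3 buffering should free the C2 aldehyde at neutral pH, so the acetal, the silyl ether and the configuration at C1 are kept.

Step 11
Reactants: 16
Product: 19 (1R,2R,3S,12S,13S)-γ-lactone of the target skeleton with CH2 at C15 (no exocyclic methylene) and with 3-O-PMB and 20-O-PMB ethers and free 12- and 13-hydroxyls, via α-iodo ether 17 (not isolated), via macrocyclic δ-lactone 18 (not isolated)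
Conditions: CrCl2 (8 equiv), THF, −30 °C; 16 and Me3SiI (1.5 equiv, in CH2Cl2) added over 10 h (final 1 mM); aq. NaHCO3; then PPTS, MeOH, 23 °C
Reagents that add atoms: none
Why: Proposed new method: Me3SiI ionises the allylic acetal to the α-iodo ether 17, two CrCl2 reduce it to an allylchromium that rests with the trivalent chromium on C5 as the (E)-γ-alkoxyallyl isomer (enol ether conjugation, OPMB cis to the small C4 methyl), and this adds through C3 to the C2 aldehyde in a closed chair transition state, after which mild acid moves the acyl group from O13 to O2. The closest known reaction type is the CrCl2/Me3SiI-mediated erythro-selective addition of γ-alkoxyallylchromium reagents from acrolein acetals to aldehydes, a Nozaki–Hiyama–Kishi-type allylation, which has not been shown for 2,3-disubstituted enal acetals or for ring closure. The 14-membered carbocycle closes by SE2′ allyl transfer in a 14-exo-trig addition to the aldehyde, and the γ-lactone closes by 5-exo-trig transacylation that opens the δ-lactone. C2 (R) is set by Felkin–Anh attack anti to the C14 branch of the C1 stereocentre held in the δ-lactone, C3 (S) by the chair with the (E)-enol ether, which places O3 anti to O2, and the C4=C5 alkene is E because C6 sits equatorial on the chromium-bearing carbon. The step needs bond formation at C3 and not C5, ring closure and not oligomerisation, and addition to the aldehyde and not the lactone; the conjugated γ-alkoxy resting state, slow addition at high dilution and the aldehyde selectivity of allylchromium reagents should secure these.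

Step 12
Reactants: 19
Product: 22 3,20-bis-O-(4-methoxybenzyl) derivative of the target, via Mannich base 20 (not isolated), via methiodide 21 (not isolated)
Conditions: LDA (5 equiv), THF, −78 °C; Me2N+=CH2 I− (Eschenmoser's salt), −78 → 23 °C; then MeI, MeOH, 23 °C; then DBU, CH2Cl2, 23 °C
Reagents that add atoms: N,N-dimethylmethyleneiminium iodide, C=[N+](C)C.[I-]
Why: Mannich reaction of the lithium enolate of the γ-lactone with Eschenmoser's salt, N-methylation and base-induced E1cB (Hofmann-type) elimination should install the exocyclic C15=C17 methylene group (α-methylenation), the excess of LDA covering the two free hydroxyls.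

Step 13
Reactants: 22
Product: 23 target
Conditions: DDQ (2.5 equiv), CH2Cl2/pH 7 phosphate buffer (10:1), 0 °C
Reagents that add atoms: none
Why: Oxidative cleavage of 4-methoxybenzyl ethers by DDQ (hydride abstraction, then hydrolysis of the oxocarbenium ions by the aqueous buffer, which also keeps the C12 hydroxyl from being tied up as a 4-methoxybenzylidene acetal) should free O3 and O20 without touching the α-methylene lactone or the trisubstituted alkenes.

Compound list
1 | geranyl bromide, (2E)-1-bromo-3,7-dimethylocta-2,6-diene | CC(C)=CCC/C(C)=C/CBr | starting material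
2 | 2-methylprop-2-en-1-ol (methallyl alcohol) | CC(=C)CO | starting material
3 | C,O-dilithium dianion of 2 | [Li]CC(=C)CO[Li] | intermediate
4 | (5E)-6,10-dimethyl-2-methylideneundeca-5,9-dien-1-ol | OCC(=C)CC/C=C(\C)CCC=C(C)C | intermediate
5 | (R)-{2-[(3E)-4,8-dimethylnona-3,7-dien-1-yl]oxiran-2-yl}methanol | OC[C@@]1(CO1)CC/C=C(\C)CCC=C(C)C | intermediate
6 | (S)-2-[(3E)-4,8-dimethylnona-3,7-dien-1-yl]oxirane-2-carbaldehyde | O=C[C@@]1(CO1)CC/C=C(\C)CCC=C(C)C | intermediate
7 | O-diisopinocampheylboryl ether (borinate) of 8 | C=CC[C@H](OB([C@@H]1C[C@@H]2C[C@@H](C2(C)C)[C@H]1C)[C@@H]1C[C@@H]2C[C@@H](C2(C)C)[C@H]1C)[C@@]1(CO1)CC/C=C(\C)CCC=C(C)C | intermediate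
8 | (1S)-1-{(2S)-2-[(3E)-4,8-dimethylnona-3,7-dien-1-yl]oxiran-2-yl}but-3-en-1-ol | C=CC[C@H](O)[C@@]1(CO1)CC/C=C(\C)CCC=C(C)C | intermediate
9 | (4S,5S,8E)-5-[(4-methoxybenzyloxy)methyl]-9,13-dimethyltetradeca-1,8,12-triene-4,5-diol | C=CC[C@H](O)[C@@](O)(COCc1ccc(OC)cc1)CC/C=C(\C)CCC=C(C)C | intermediate
10 | 4-O-acryloyl ester of 9 | C=CC[C@H](OC(=O)C=C)[C@@](O)(COCc1ccc(OC)cc1)CC/C=C(\C)CCC=C(C)C | intermediate
11 | (6S)-6-[(2S,5E)-2-hydroxy-1-(4-methoxybenzyloxy)-6,10-dimethylundeca-5,9-dien-2-yl]-5,6-dihydro-2H-pyran-2-one | O=C1C=CC[C@H](O1)[C@@](O)(COCc1ccc(OC)cc1)CC/C=C(\C)CCC=C(C)C | intermediate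
12 | (6S)-6-[(2S,5E,9E)-2-hydroxy-1-(4-methoxybenzyloxy)-6,10-dimethyl-11-oxoundeca-5,9-dien-2-yl]-5,6-dihydro-2H-pyran-2-one | O=C1C=CC[C@H](O1)[C@@](O)(COCc1ccc(OC)cc1)CC/C=C(\C)CC/C=C(\C)C=O | intermediate
13 | bis(4-methoxybenzyl) acetal of enal 12 with free 12-hydroxyl | O=C1C=CC[C@H](O1)[C@@](O)(COCc1ccc(OC)cc1)CC/C=C(\C)CC/C=C(\C)C(OCc1ccc(OC)cc1)OCc1ccc(OC)cc1 | intermediate
14 | 12-O-trimethylsilyl ether of 13 | O=C1C=CC[C@H](O1)[C@@](O[Si](C)(C)C)(COCc1ccc(OC)cc1)CC/C=C(\C)CC/C=C(\C)C(OCc1ccc(OC)cc1)OCc1ccc(OC)cc1 | intermediate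
15 | (4R,6S)-4-(1,3-dithian-2-yl) δ-lactone (4,6-trans adduct of 14) | O=C1C[C@H](C2SCCCS2)C[C@H](O1)[C@@](O[Si](C)(C)C)(COCc1ccc(OC)cc1)CC/C=C(\C)CC/C=C(\C)C(OCc1ccc(OC)cc1)OCc1ccc(OC)cc1 | intermediate
16 | (2S,4R)-4-formyl δ-lactone (C2 aldehyde, C3 acetal) | O=C1C[C@H](C=O)C[C@H](O1)[C@@](O[Si](C)(C)C)(COCc1ccc(OC)cc1)CC/C=C(\C)CC/C=C(\C)C(OCc1ccc(OC)cc1)OCc1ccc(OC)cc1 | intermediate
17 | α-iodo ether: 16 with one acetal PMB-oxy group replaced by iodine (mixture at C3) | O=C1C[C@H](C=O)C[C@H](O1)[C@@](O[Si](C)(C)C)(COCc1ccc(OC)cc1)CC/C=C(\C)CC/C=C(\C)C(I)OCc1ccc(OC)cc1 | intermediate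
18 | (1R,2R,3S,12S,13S) 14-membered carbocycle bridged by the C16–O13 δ-lactone; 2-OH, 3-O-PMB, 12-O-SiMe3, 20-O-PMB | O=C1C[C@H]2C[C@H](O1)[C@@](O[Si](C)(C)C)(COCc3ccc(OC)cc3)CC/C=C(\C)CC/C=C(\C)[C@H](OCc3ccc(OC)cc3)[C@@H]2O | intermediate
19 | (1R,2R,3S,12S,13S) trans-fused γ-lactone (C16–O2) with CH2 at C15; 3-O-PMB, 20-O-PMB, free 12- and 13-OH | C1C(=O)O[C@@H]2[C@@H]1C[C@H](O)[C@@](O)(COCc3ccc(OC)cc3)CC/C=C(\C)CC/C=C(\C)[C@@H]2OCc1ccc(OC)cc1 | intermediate
20 | 15-(dimethylaminomethyl) derivative of 19 (Mannich base, C15 unassigned) | CN(C)CC1C(=O)O[C@@H]2[C@@H]1C[C@H](O)[C@@](O)(COCc3ccc(OC)cc3)CC/C=C(\C)CC/C=C(\C)[C@@H]2OCc1ccc(OC)cc1 | intermediate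
21 | trimethylammonium iodide from 20 | C[N+](C)(C)CC1C(=O)O[C@@H]2[C@@H]1C[C@H](O)[C@@](O)(COCc3ccc(OC)cc3)CC/C=C(\C)CC/C=C(\C)[C@@H]2OCc1ccc(OC)cc1.[I-] | intermediate
22 | 3,20-bis-O-(4-methoxybenzyl) derivative of the target | C=C1C(=O)O[C@@H]2[C@@H]1C[C@H](O)[C@@](O)(COCc3ccc(OC)cc3)CC/C=C(\C)CC/C=C(\C)[C@@H]2OCc1ccc(OC)cc1 | intermediate
23 | target, (1R,2R,3S,12S,13S) | C=C1C(=O)O[C@@H]2[C@@H]1C[C@H](O)[C@@](O)(CO)CC/C=C(\C)CC/C=C(\C)[C@@H]2O | target

Total step count: 13. Longest linear sequence: 13 steps (from 1 and 2).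

Steps most likely to fail

1. Step 11 (labelled step). The allylchromium may form the bond through C5 instead of C3 (12-membered ring), control of the new C4=C5 geometry may be lost, Me3SiI may strip 4-methoxybenzyl groups before reduction, or chains may oligomerise. The fallback uses known chemistry, a titanium-mediated pinacol macrocyclisation of a dialdehyde followed by correction of C3, and sets out from 16. PPTS in acetone/H2O hydrolyses the acetal and the silyl ether to the dialdehyde F1. TiCl3(DME)1.5 and Zn–Cu couple in DME at 25 °C under high dilution close the same C2–C3 bond to the macrocyclic diol F2, expected mainly as the threo isomer. MnO2 oxidises only the allylic C3 hydroxyl to the α-hydroxy enone F3. Zn(BH4)2 reduces it under chelation by the free C2 hydroxyl to the erythro diol F4. PPTS in MeOH moves the lactone to O2 and gives the γ-lactone triol F5. α-Methylenation as in step 12, through the Mannich base F6 and the methiodide F7, gives the α-methylene lactone F8, and DDQ as in step 13 brings the sequence back to the route at 23.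

2. Step 7. Cross-metathesis of the hindered isopropylidene terminus may stall, or metathesis may compete at the internal C8=C9 alkene and cut the chain. The fallback sets out from 10: ring-closing metathesis alone gives 11, which is isolated; SeO2 (cat.) with t-BuOOH and salicylic acid in CH2Cl2 oxidises the terminal (E)-methyl group to the allylic alcohol F9; MnO2 oxidises it and the sequence comes back at 12.

3. Step 9. The hard lithium reagent may add 1,2 to the lactone carbonyl or deprotonate the γ-position instead of adding in conjugate fashion. The fallback sets out from 14: Michael addition of nitromethane with DBU (soft nitronate, same trans selectivity) gives the nitromethyl lactone F10, and a buffered Nef reaction (NaOMe, MeOH; then TiCl3, NH4OAc, pH 6) comes back at 16.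

Further compounds
F1 | step 11 | dialdehyde: 16 with the acetal hydrolysed to the enal and the 12-hydroxyl free | O=C1C[C@H](C=O)C[C@H](O1)[C@@](O)(COCc1ccc(OC)cc1)CC/C=C(\C)CC/C=C(\C)C=O
F2 | step 11 | macrocyclic (2R,3R)-diol (threo), δ-lactone on O13, 20-O-PMB | O=C1C[C@H]2C[C@H](O1)[C@@](O)(COCc3ccc(OC)cc3)CC/C=C(\C)CC/C=C(\C)[C@@H](O)[C@@H]2O
F3 | step 11 | macrocyclic (2R)-2-hydroxy-3-oxo enone, δ-lactone on O13, 20-O-PMB | O=C1C[C@H]2C[C@H](O1)[C@@](O)(COCc3ccc(OC)cc3)CC/C=C(\C)CC/C=C(\C)C(=O)[C@@H]2O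
F4 | step 11 | macrocyclic (2R,3S)-diol (erythro), δ-lactone on O13, 20-O-PMB | O=C1C[C@H]2C[C@H](O1)[C@@](O)(COCc3ccc(OC)cc3)CC/C=C(\C)CC/C=C(\C)[C@H](O)[C@@H]2O
F5 | step 11 | γ-lactone with CH2 at C15, free 3-, 12- and 13-hydroxyls, 20-O-PMB | C1C(=O)O[C@@H]2[C@@H]1C[C@H](O)[C@@](O)(COCc3ccc(OC)cc3)CC/C=C(\C)CC/C=C(\C)[C@@H]2O
F6 | step 11 | 15-(dimethylaminomethyl) derivative of F5 | CN(C)CC1C(=O)O[C@@H]2[C@@H]1C[C@H](O)[C@@](O)(COCc3ccc(OC)cc3)CC/C=C(\C)CC/C=C(\C)[C@@H]2O
F7 | step 11 | trimethylammonium iodide from F6 | C[N+](C)(C)CC1C(=O)O[C@@H]2[C@@H]1C[C@H](O)[C@@](O)(COCc3ccc(OC)cc3)CC/C=C(\C)CC/C=C(\C)[C@@H]2O.[I-]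
F8 | step 11 | 20-O-(4-methoxybenzyl) derivative of the target | C=C1C(=O)O[C@@H]2[C@@H]1C[C@H](O)[C@@](O)(COCc3ccc(OC)cc3)CC/C=C(\C)CC/C=C(\C)[C@@H]2O
F9 | step 7 | (6S)-6-[(2S,5E,9E)-2,11-dihydroxy-1-(4-methoxybenzyloxy)-6,10-dimethylundeca-5,9-dien-2-yl]-5,6-dihydro-2H-pyran-2-one | O=C1C=CC[C@H](O1)[C@@](O)(COCc1ccc(OC)cc1)CC/C=C(\C)CC/C=C(\C)CO
F10 | step 9 | (4R,6S)-4-(nitromethyl) δ-lactone (4,6-trans nitromethane adduct of 14) | O=C1C[C@H](C[N+](=O)[O-])C[C@H](O1)[C@@](O[Si](C)(C)C)(COCc1ccc(OC)cc1)CC/C=C(\C)CC/C=C(\C)C(OCc1ccc(OC)cc1)OCc1ccc(OC)cc1
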